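| setting | north-west | flask |
|---|---|---|
| J | 0.075 M | 0.050 M |
| Q | 0.090 M | 0.0900 M |
| remark | run made earlier |  |
| time |  | 4.0 min |

north-west run (percent of the J charged)

| time / s | L / % |
|---|---|
| 10.0 | 8.0 |
| 15.0 | 11.1 |
| 25.0 | 14.5 |
| 30.0 | 16.7 |
| 40.0 | 18.8 |
| 50.0 | 20.5 |

(standard deviation of a reading: 0.3 percentage points)

- the best time, 4.0 min at the latest, for L
- the amount of L, in percent of the J charged, at that time

- the earlier runs were read with a standard deviation of 0.3 percentage points

The north-west run is still gaining L at its last reading, 20.5 % at 50.0 s, but its last 10.0 s add 1.7 points, where its first 10.0 s gave 8.0 %. Yet L then holds 17.1 % of the Q charged, so a way back from L is worth reckoning with. Counting J and Q as lost to L and nothing else, that reading gives 3.46 M⁻¹ for the holding ratio, the mass-action ratio of L over free J times free Q. For J + Q ⇌ L, L rises while this ratio lies below the equilibrium constant and falls above it.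

The flask charges the same Q with less J, so an estimate of this text's own, keeping the ratio at its north-west value although that run was still rising and taking flask Q as charged, puts free J at 76.3 % and L at 23.7 %. The forecast gives 26 % (range 20 % to 35 %) at 4 min (range 1.5 min to 4 min): “Nothing yet shows L falling, so I expect a plateau”.

The flask peaks at 1.42 min with 24.1 %, and holds 15.4 % at 4.00 min.

    J → X (k = 6.20 × 10⁻⁴ s⁻¹)
    J + Q ⇌ L (K = 11.0 M⁻¹, k = 0.110 M⁻¹ s⁻¹)
    Q → Z (k = 0.00510 s⁻¹)
    2 J → D (k = 0.0810 M⁻¹ s⁻¹)
    Q → E (k = 2.70 × 10⁻⁵ s⁻¹)

At that peak the flask has J at 44.4 % and D at 28.2 % of the J charged. The holding ratio, 3.46 M⁻¹ from the north-west reading with losses to L counted and nothing else, stands on free amounts at 11.0 M⁻¹ at the flask's peak, meeting the constant 11 M⁻¹. The neighbour with 0.15 M of Q stands at 17.4 M⁻¹ at 4.00 min, above that constant, with L at 23.8 % against its best of 36.1 %.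

The readings are calculated for substances that don't exist; scatter was added.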